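**Retrosynthetic overview**
1. Target 22 ⇒ cross-metathesis at C12=C13: allyl-decalin diol 15 + (S)-acetoxy methylene lactone 21 (two steps from (S)-3-hydroxy-γ-butyrolactone 16).
2. Diol 15 ⇒ LiAlH4 reduction (C3 ketone, C19 ester, auxiliary released) of bicyclic keto ester 14.
3. 14 ⇒ key step: the C4–C5 bond is made by oxidative polarity reversal of a β-keto ester enolate. The electrophilic C4 radical (a one-electron enolonium equivalent) attacks the C5=C10 alkene, then C10 attacks C9; copper oxidation gives C8=C17.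
4. Acyclic trienyl keto ester 10 ⇒ γ-alkylation of the 8-phenylmenthyl 2-methylacetoacetate dianion with bromide 5, which comes from geranyl acetate 1 (allylic oxidation, allyl–vinyl coupling, bromination).
5. Ring order: ring A, then ring B, in one flask; the lactone ring is bought as 16 and attached last.

Numbering: labdane numbering is used (C4 quaternary, C10 angular methyl, C8 exocyclic methylene, C9 side chain, lactone C13–C16).

Assumption: the facial bias of an 8-phenylmenthyl α-methyl β-keto ester radical is taken as (−)-auxiliary → 10β-methyl (normal) series, so the (+)-auxiliary 6 is used for the ent series needed here; if the sense proves opposite, the (−)-auxiliary is used and nothing else changes.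

**Route**

Step 1
Reactants: 1 geranyl acetate, (2E)-3,7-dimethylocta-2,6-dien-1-yl acetate
Product: 2 (2E,6E)-8-hydroxy-3,7-dimethylocta-2,6-dien-1-yl acetate
Conditions: SeO2 (10 mol %), salicylic acid (10 mol %), t-BuOOH (70% aq, 3.5 equiv), CH2Cl2, 25 °C, 36 h
Reagents that add atoms: tert-butyl hydroperoxide CC(C)(C)OO (oxygen source, passed on through selenium dioxide O=[Se]=O)
Why: Selenium dioxide allylic oxidation (ene reaction, then [2,3]-sigmatropic shift) attacks the (E)-methyl of the electron-rich terminal alkene, because the 2,3-alkene is deactivated by its allylic acetate, and gives the (E)-allylic alcohol.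

Step 2
Reactants: 2 (2E,6E)-8-hydroxy-3,7-dimethylocta-2,6-dien-1-yl acetate; 3 tributyl(vinyl)stannane
Product: 4 (2E,6E)-2,6-dimethyldeca-2,6,9-trien-1-ol
Conditions: Pd(dba)2 (3 mol %), LiCl (3 equiv), DMF, 25–40 °C
Reagents that add atoms: none
Why: Stille allyl–vinyl coupling, in which zerovalent palladium ionises only the allylic acetate (the allylic alcohol is inert) and the vinyl group is delivered to the primary terminus of the π-allyl complex with the E geometry kept.

Step 3
Reactants: 4 (2E,6E)-2,6-dimethyldeca-2,6,9-trien-1-ol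
Product: 5 (2E,6E)-1-bromo-2,6-dimethyldeca-2,6,9-triene
Conditions: CBr4 (1.2 equiv), PPh3 (1.25 equiv), CH2Cl2, 0 °C, 30 min, used at once
Reagents that add atoms: tetrabromomethane BrC(Br)(Br)Br
Why: Appel bromination converts the primary allylic alcohol to the bromide under neutral conditions, without allylic transposition or migration of the skipped diene.

Step 4
Reactants: 6 (+)-8-phenylmenthol, (1S,2R,5S)-5-methyl-2-(2-phenylpropan-2-yl)cyclohexan-1-ol; 7 ethyl 2-methyl-3-oxobutanoate (racemic)
Product: 8 (1S,2R,5S)-5-methyl-2-(2-phenylpropan-2-yl)cyclohexyl 2-methyl-3-oxobutanoate (both C2 epimers)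
Conditions: 7 (3 equiv), DMAP (0.3 equiv), toluene, reflux through 4 Å sieves (EtOH removed), 24 h
Reagents that add atoms: none
Why: DMAP-catalysed transesterification of a β-keto ester is driven by removal of ethanol and tolerates the hindered secondary alcohol; the C2 centre is planarised later, so the epimer mixture does not matter.

Step 5
Reactants: 8 (1S,2R,5S)-5-methyl-2-(2-phenylpropan-2-yl)cyclohexyl 2-methyl-3-oxobutanoate; 5 (2E,6E)-1-bromo-2,6-dimethyldeca-2,6,9-triene
Product: 10 (1S,2R,5S)-5-methyl-2-(2-phenylpropan-2-yl)cyclohexyl (6E,10E)-2,6,10-trimethyl-3-oxotetradeca-6,10,13-trienoate (both C2 epimers), via dilithium dianion 9 (not isolated)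
Conditions: LiN(iPr)2 (2.1 equiv), THF, 0 °C, 30 min; 5 (1.0 equiv), −78 → 0 °C; aq NH4Cl
Reagents that add atoms: none
Why: Weiler dianion alkylation, in which the more basic γ-carbanion displaces the primary allylic bromide by SN2, giving only γ-alkylation and leaving both E alkenes untouched.

Step 6
Reactants: 10 (1S,2R,5S)-5-methyl-2-(2-phenylpropan-2-yl)cyclohexyl (6E,10E)-2,6,10-trimethyl-3-oxotetradeca-6,10,13-trienoate
Product: 14 (1S,2R,5S)-5-methyl-2-(2-phenylpropan-2-yl)cyclohexyl (1S,4aS,5R,8aS)-1,4a-dimethyl-6-methylidene-2-oxo-5-(prop-2-en-1-yl)decahydronaphthalene-1-carboxylate, via C4 keto ester radical 11 (not isolated), via monocyclic C10 radical 12 (not isolated), via bicyclic C8 radical 13 (not isolated)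
Conditions: Mn(OAc)3·2H2O (2.2 equiv), Cu(OAc)2·H2O (1.0 equiv), degassed AcOH, 25 → 40 °C, 20 h
Reagents that add atoms: none
Why: Manganese triacetate/copper diacetate oxidative free-radical polyene cyclization, in which one-electron oxidation turns the normally nucleophilic enolate carbon C4 into an electrophilic radical that bonds to the nucleophilic alkene carbon C5; the (E,E)-diene then closes 6-endo/6-endo through chair–chair transition states to the trans-decalin (C10 methyl axial, H-5 and H-9 axial, allyl equatorial), the ester ends up axial and syn to the C10 methyl because the α-methyl lies syn to the ketone oxygen in the radical, the phenyl group of the auxiliary shields one face of the radical and so fixes the absolute sense, and divalent copper oxidises the tertiary C8 radical to the exocyclic alkene.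

Step 7
Reactants: 14 bicyclic keto ester (name as in step 6)
Product: 15 (1R,2R,4aS,5R,8aS)-1-(hydroxymethyl)-1,4a-dimethyl-6-methylidene-5-(prop-2-en-1-yl)decahydronaphthalen-2-ol
Conditions: LiAlH4 (4 equiv), THF, 0 °C → reflux, 6 h; Fieser work-up; 6 recovered on chromatography
Reagents that add atoms: none
Why: Lithium aluminium hydride reduction, in which hydride adds axially to the C3 ketone from the face away from the axial C4 and C10 substituents to give the equatorial alcohol, and then reduces the neopentyl ester to the C19 carbinol with release of the auxiliary.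

Step 8
Reactants: 16 (S)-3-hydroxy-γ-butyrolactone, (4S)-4-hydroxyoxolan-2-one
Product: 20 (4S)-4-hydroxy-3-methylideneoxolan-2-one, via dilithium lactone dianion 17 (not isolated), via trans Mannich base 18 (not isolated), via trimethylammonium iodide 19 (not isolated)
Conditions: LiN(iPr)2 (2.2 equiv), THF, −78 → −40 °C; CH2=NMe2+ I− (1.2 equiv), −78 → 0 °C; aq NH4Cl; crude amine, MeI (5 equiv), MeOH, 25 °C; aq NaHCO3, CH2Cl2, 25 °C
Reagents that add atoms: N,N-dimethylmethyleneiminium iodide (Eschenmoser's salt) C=[N+](C)C.[I-]; iodomethane CI (its methyl and iodide end in intermediate 19 only)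
Why: Fráter–Seebach dianion formation (the alkoxide cannot leave, so no β-elimination), Mannich reaction with Eschenmoser's salt, N-methylation and Hofmann-type E1cB loss of trimethylamine give the α-methylene lactone without touching the C14 carbinol centre.

Step 9
Reactants: 20 (4S)-4-hydroxy-3-methylideneoxolan-2-one
Product: 21 (3S)-4-methylidene-5-oxooxolan-3-yl acetate
Conditions: Ac2O (1.5 equiv), pyridine (2 equiv), CH2Cl2, 0 → 25 °C
Reagents that add atoms: acetic anhydride CC(=O)OC(C)=O
Why: O-acylation of the secondary alcohol with retention at C14, run without DMAP so that no nucleophile adds SN2′ to the Morita–Baylis–Hillman-type acetate.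

Step 10
Reactants: 15 allyl-decalin diol (name as in step 7); 21 (3S)-4-methylidene-5-oxooxolan-3-yl acetate
Product: 22 (3S,4E)-4-{2-[(1R,4aS,5R,6R,8aS)-6-hydroxy-5-(hydroxymethyl)-5,8a-dimethyl-2-methylidenedecahydronaphthalen-1-yl]ethylidene}-5-oxooxolan-3-yl acetate (14-O-acetylandrographolide, CNP0077248.1)
Conditions: 21 (3 equiv), second-generation Hoveyda–Grubbs catalyst, dichloro[1,3-bis(2,4,6-trimethylphenyl)imidazolidin-2-ylidene](2-isopropoxybenzylidene)ruthenium, C31H38Cl2N2ORu (10 mol %), 2,6-dichloro-1,4-benzoquinone (20 mol %), toluene, 60 °C, argon sparge, 16 h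
Reagents that add atoms: none
Why: Olefin cross-metathesis between the unhindered terminal alkene of 15 and the 1,1-disubstituted electron-poor methylene lactone (which does not homodimerise), with the hindered C8 exocyclic methylene and the free hydroxyls inert; the E-alkylidene lactone (C11 anti to the lactone carbonyl) is the thermodynamic product and C14 arrives unchanged from 21.

**Compound list**
1 | geranyl acetate | CC(C)=CCC/C(C)=C/COC(C)=O | starting material
2 | (2E,6E)-8-hydroxy-3,7-dimethylocta-2,6-dien-1-yl acetate | OC/C(C)=C/CC/C(C)=C/COC(C)=O | intermediate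
3 | tributyl(vinyl)stannane | C=C[Sn](CCCC)(CCCC)CCCC | starting material
4 | (2E,6E)-2,6-dimethyldeca-2,6,9-trien-1-ol | OC/C(C)=C/CC/C(C)=C/CC=C | intermediate
5 | (2E,6E)-1-bromo-2,6-dimethyldeca-2,6,9-triene | BrC/C(C)=C/CC/C(C)=C/CC=C | intermediate
6 | (+)-8-phenylmenthol, (1S,2R,5S)-5-methyl-2-(2-phenylpropan-2-yl)cyclohexan-1-ol | C[C@H]1CC[C@H](C(C)(C)c2ccccc2)[C@@H](O)C1 | starting material
7 | ethyl 2-methyl-3-oxobutanoate (racemic) | CCOC(=O)C(C)C(C)=O | starting material
8 | (1S,2R,5S)-8-phenylmenthyl 2-methyl-3-oxobutanoate (C2 epimers) | CC(=O)C(C)C(=O)O[C@H]1C[C@@H](C)CC[C@@H]1C(C)(C)c1ccccc1 | intermediate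
9 | dilithium dianion of 8 | [Li+].[Li+].C=C([O-])C(C)=C([O-])O[C@H]1C[C@@H](C)CC[C@@H]1C(C)(C)c1ccccc1 | intermediate
10 | (1S,2R,5S)-8-phenylmenthyl (6E,10E)-2,6,10-trimethyl-3-oxotetradeca-6,10,13-trienoate (C2 epimers) | C=CC/C=C(\C)CC/C=C(\C)CCC(=O)C(C)C(=O)O[C@H]1C[C@@H](C)CC[C@@H]1C(C)(C)c1ccccc1 | intermediate
11 | C4 (α-keto ester) radical of 10 | C=CC/C=C(\C)CC/C=C(\C)CCC(=O)[C](C)C(=O)O[C@H]1C[C@@H](C)CC[C@@H]1C(C)(C)c1ccccc1 | intermediate
12 | monocyclic C10 radical (ring A closed, C4 and C5 set) | C=CC/C=C(\C)CC[C@@H]1[C@](C)(C(=O)O[C@H]2C[C@@H](C)CC[C@@H]2C(C)(C)c2ccccc2)C(=O)CC[C]1C | intermediate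
13 | bicyclic C8 tertiary radical (trans-decalin) | C[C]1CC[C@@H]2[C@](C)(C(=O)O[C@H]3C[C@@H](C)CC[C@@H]3C(C)(C)c3ccccc3)C(=O)CC[C@@]2(C)[C@@H]1CC=C | intermediate
14 | (1S,2R,5S)-8-phenylmenthyl (1S,4aS,5R,8aS)-1,4a-dimethyl-6-methylidene-2-oxo-5-(prop-2-en-1-yl)decahydronaphthalene-1-carboxylate | C=C1CC[C@@H]2[C@](C)(C(=O)O[C@H]3C[C@@H](C)CC[C@@H]3C(C)(C)c3ccccc3)C(=O)CC[C@@]2(C)[C@@H]1CC=C | intermediate
15 | (1R,2R,4aS,5R,8aS)-1-(hydroxymethyl)-1,4a-dimethyl-6-methylidene-5-(prop-2-en-1-yl)decahydronaphthalen-2-ol | C=C1CC[C@@H]2[C@](C)(CO)[C@H](O)CC[C@@]2(C)[C@@H]1CC=C | intermediate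
16 | (S)-3-hydroxy-γ-butyrolactone, (4S)-4-hydroxyoxolan-2-one | C1C(=O)OC[C@H]1O | starting material
17 | dilithium dianion of 16 | [Li+].[Li+].C1=C([O-])OC[C@H]1[O-] | intermediate
18 | trans-(3S,4S)-3-[(dimethylamino)methyl]-4-hydroxyoxolan-2-one | CN(C)C[C@@H]1C(=O)OC[C@H]1O | intermediate
19 | [(3S,4S)-4-hydroxy-2-oxooxolan-3-yl]methyl-trimethylammonium iodide | C[N+](C)(C)C[C@@H]1C(=O)OC[C@H]1O.[I-] | intermediate
20 | (4S)-4-hydroxy-3-methylideneoxolan-2-one ((S)-tulipalin B) | C=C1C(=O)OC[C@H]1O | intermediate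
21 | (3S)-4-methylidene-5-oxooxolan-3-yl acetate | C=C1C(=O)OC[C@H]1OC(C)=O | intermediate
22 | 14-O-acetylandrographolide (CNP0077248.1) | C=C1CC[C@@H]2[C@](C)(CO)[C@H](O)CC[C@@]2(C)[C@@H]1C/C=C1/C(=O)OC[C@H]1OC(C)=O | target

**Count**
Total steps: 10. Longest linear sequence: 7 (steps 1, 2, 3, 5, 6, 7, 10); steps 4, 8 and 9 are side branches.

**Three steps most likely to fail**

Step 6 (key bicyclization). The risks are the level and sense of auxiliary control, copper oxidation of radical 12 before ring B closes, and endocyclic alkene isomers. The fallback sets out from bromide 5 and comes back to the route at diol 15. (−)-8-Phenylmenthol and 2,2,6-trimethyl-4H-1,3-dioxin-4-one in refluxing xylene give (1R,2S,5R)-8-phenylmenthyl 3-oxobutanoate F1. Its dianion is alkylated with 5 to the α-unsubstituted trienyl keto ester F2. Mn(OAc)3·2H2O and Cu(OAc)2·H2O with Yb(OTf)3 in CF3CH2OH at 0 °C then cyclise the two-point chelated enolate radical, whose ester conformation is locked; with the (−)-auxiliary this chelated mode is expected to give the ent series, yielding the bicyclic β-keto ester F3 (C5, C9 and C10 set, C4 still enolisable). K2CO3 and MeI in acetone methylate C4 from the face opposite the axial C10 methyl, giving the axial ester F4, and LiAlH4 reduces F4 to 15.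

Step 10 (cross-metathesis). The risks are the hindered 1,1-disubstituted partner carrying an allylic acetate, a trisubstituted product, and alkene isomerisation. The fallback sets out from diol 15 and lactone 16 and comes back at target 22. 2,2-Dimethoxypropane and PPTS convert 15 into the 3,19-acetonide F6, and OsO4 (cat.) with NaIO4 and 2,6-lutidine cleaves only the monosubstituted alkene to the C12 aldehyde F7. Lactone 16 is silylated to the tert-butyldimethylsilyl ether F8 and trapped with LiN(iPr)2 and Me3SiCl (internal quench, −78 °C, no free enolate) as the silyl ketene acetal F9. Mukaiyama aldol addition of F9 to F7 (BF3·OEt2, −78 °C) gives the β-hydroxy lactone F10; MsCl and Et3N give the mesylate F11, and DBU eliminates the mesylate in preference to the silyloxy group to give the E-alkylidene lactone F12. HF·pyridine frees the C14 alcohol (3,19-O-isopropylideneandrographolide F13), Ac2O and pyridine give the 14-acetate F14, and aqueous acetic acid removes the acetonide to give 22.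

Step 8 (methylenation of the hydroxy lactone). The risks are fragmentation of dianion 17 and loss of the small, water-soluble, base-sensitive product during quaternisation and elimination. The fallback does not set out from a numbered compound: it replaces 16–19 by two purchased compounds, (tert-butyldimethylsilyloxy)acetaldehyde and 1,1,1,3,3,3-hexafluoropropan-2-yl acrylate, and comes back at 20. An asymmetric Morita–Baylis–Hillman reaction (β-isocupreidine 10 mol %, DMF, −55 °C) gives the (S)-adduct, 1,1,1,3,3,3-hexafluoropropan-2-yl (3S)-4-(tert-butyldimethylsilyloxy)-3-hydroxy-2-methylidenebutanoate F5; the catalyst's usual sense corresponds to S here because CH2OSi outranks the vinyl carbon. Aqueous HCl in THF removes the silyl group, and the primary alcohol lactonises onto the activated ester to give 20, whose rotation is checked against material made from 16.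

**Further compounds**
F1 | step 6 | (1R,2S,5R)-8-phenylmenthyl 3-oxobutanoate | CC(=O)CC(=O)O[C@@H]1C[C@H](C)CC[C@H]1C(C)(C)c1ccccc1
F2 | step 6 | (1R,2S,5R)-8-phenylmenthyl (6E,10E)-6,10-dimethyl-3-oxotetradeca-6,10,13-trienoate | C=CC/C=C(\C)CC/C=C(\C)CCC(=O)CC(=O)O[C@@H]1C[C@H](C)CC[C@H]1C(C)(C)c1ccccc1
F3 | step 6 | (1R,2S,5R)-8-phenylmenthyl (4aR,5R,8aR)-4a-methyl-6-methylidene-2-oxo-5-(prop-2-en-1-yl)decahydronaphthalene-1-carboxylate (C1 epimers and enol) | C=C1CC[C@@H]2C(C(=O)O[C@@H]3C[C@H](C)CC[C@H]3C(C)(C)c3ccccc3)C(=O)CC[C@@]2(C)[C@@H]1CC=C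
F4 | step 6 | (1R,2S,5R)-8-phenylmenthyl (1S,4aS,5R,8aS)-1,4a-dimethyl-6-methylidene-2-oxo-5-(prop-2-en-1-yl)decahydronaphthalene-1-carboxylate | C=C1CC[C@@H]2[C@](C)(C(=O)O[C@@H]3C[C@H](C)CC[C@H]3C(C)(C)c3ccccc3)C(=O)CC[C@@]2(C)[C@@H]1CC=C
F5 | step 8 | 1,1,1,3,3,3-hexafluoropropan-2-yl (3S)-4-(tert-butyldimethylsilyloxy)-3-hydroxy-2-methylidenebutanoate | C=C(C(=O)OC(C(F)(F)F)C(F)(F)F)[C@H](O)CO[Si](C)(C)C(C)(C)C
F6 | step 10 | 3,19-O-isopropylidene derivative of 15 | C=C1CC[C@@H]2[C@](C)(COC(C)(C)O3)[C@H]3CC[C@@]2(C)[C@@H]1CC=C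
F7 | step 10 | C12 aldehyde of the 3,19-acetonide (14,15,16-trinorlabd-8(17)-en-12-al type) | C=C1CC[C@@H]2[C@](C)(COC(C)(C)O3)[C@H]3CC[C@@]2(C)[C@@H]1CC=O
F8 | step 10 | (4S)-4-(tert-butyldimethylsilyloxy)oxolan-2-one | C1C(=O)OC[C@H]1O[Si](C)(C)C(C)(C)C
F9 | step 10 | (3S)-3-(tert-butyldimethylsilyloxy)-5-(trimethylsilyloxy)-2,3-dihydrofuran | C1=C(O[Si](C)(C)C)OC[C@H]1O[Si](C)(C)C(C)(C)C
F10 | step 10 | aldol adduct, 12-hydroxy-14-O-silyl lactone on the 3,19-acetonide (C12 epimers, C13/C14 trans) | C=C1CC[C@@H]2[C@](C)(COC(C)(C)O3)[C@H]3CC[C@@]2(C)[C@@H]1CC(O)[C@@H]1C(=O)OC[C@H]1O[Si](C)(C)C(C)(C)C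
F11 | step 10 | 12-O-mesylate of F10 | C=C1CC[C@@H]2[C@](C)(COC(C)(C)O3)[C@H]3CC[C@@]2(C)[C@@H]1CC(OS(C)(=O)=O)[C@@H]1C(=O)OC[C@H]1O[Si](C)(C)C(C)(C)C
F12 | step 10 | 14-O-(tert-butyldimethylsilyl)-3,19-O-isopropylideneandrographolide | C=C1CC[C@@H]2[C@](C)(COC(C)(C)O3)[C@H]3CC[C@@]2(C)[C@@H]1C/C=C1/C(=O)OC[C@H]1O[Si](C)(C)C(C)(C)C
F13 | step 10 | 3,19-O-isopropylideneandrographolide | C=C1CC[C@@H]2[C@](C)(COC(C)(C)O3)[C@H]3CC[C@@]2(C)[C@@H]1C/C=C1/C(=O)OC[C@H]1O
F14 | step 10 | 14-O-acetyl-3,19-O-isopropylideneandrographolide | C=C1CC[C@@H]2[C@](C)(COC(C)(C)O3)[C@H]3CC[C@@]2(C)[C@@H]1C/C=C1/C(=O)OC[C@H]1OC(C)=O
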